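**Retrosynthetic overview**

- The route rests on the chain at C8 of ring A: the benzylic C1''H2 is bonded to the carbinol carbon C2'', and C2'' carries the isopropenyl carbon C3''. Read as aryl electrophile–CH2–CH(boron)–migrating group, this is what a vinylboron ate complex gives after a 1,2-metallate shift.
- The C2''–OH goes back to a C2''–B(pin) bond of the same configuration, and the three phenols go back to MOM ethers.
- C8–C1'' and C2''–C3'' are cut together, giving 8-iodo-tris(MOM)-kaempferide and an isopropenyl(vinyl)borate made from isopropenylboronic acid pinacol ester and vinylMgBr. They are joined under a chiral palladium catalyst.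
- The 8-iodide goes back to kaempferide by MOM etherification and iodination at C8.
- No ring is formed. Rings A, C and B all come intact from kaempferide.

Key step: step 3

Remark on the chemistry: the (Rp,Rp) antipode of MandyPhos is specified on the assumption that the (Sp,Sp) antipode leads to the (R) series when the migrating group outranks the ArCH2 arm. The sense is to be checked by MTPA ester analysis of the derived carbinol, and the ligand antipode is exchanged if it proves opposite.

**Route**

Step 1
Reactants: 1 kaempferide (3,5,7-trihydroxy-2-(4-methoxyphenyl)-4H-chromen-4-one)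
Product: 2 3,5,7-tris(methoxymethoxy)-2-(4-methoxyphenyl)-4H-chromen-4-one (tris-MOM ether of kaempferide)
Conditions: NaH (4 equiv), MOMCl (4 equiv), DMF, argon, 0 °C to rt
Reagents that add atoms: chloromethyl methyl ether, COCCl
Why: Williamson-type O-alkylation, in which excess NaH in DMF deprotonates all three hydroxyls, including the hydrogen-bonded 5-OH that amine bases leave untouched, and the phenoxides are trapped by the reactive alpha-chloro ether.

Step 2
Reactants: 2 tris-MOM ether of kaempferide
Product: 3 8-iodo-3,5,7-tris(methoxymethoxy)-2-(4-methoxyphenyl)-4H-chromen-4-one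
Conditions: NIS (1.1 equiv), DMF, rt, dark
Reagents that add atoms: N-iodosuccinimide, O=C1CCC(=O)N1I
Why: Electrophilic aromatic iodination should go to C8, which is para to the 5-O-MOM and ortho to the 7-O-MOM group and less crowded than C6 between two MOM-oxy groups, as is usual for 5,7-dialkoxyflavones; ring B is deactivated by the chromone and the acid-free medium keeps the acetals.

Step 3
Reactants: 4 isopropenylboronic acid pinacol ester, 5 vinylmagnesium bromide, 3 8-iodo-3,5,7-tris(methoxymethoxy)-2-(4-methoxyphenyl)-4H-chromen-4-one
Product: 7 3,5,7-tris(methoxymethoxy)-2-(4-methoxyphenyl)-8-[(2S)-3-methyl-2-(4,4,5,5-tetramethyl-1,3,2-dioxaborolan-2-yl)but-3-en-1-yl]-4H-chromen-4-one, via bromomagnesium isopropenyl(vinyl)pinacolatoborate 6 (not isolated)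
Conditions: 4 (1.5 equiv), 5 (1.4 equiv), THF, 0 °C to rt; then 3 (1.0 equiv), Pd(OAc)2 (3 mol%), (Rp,Rp)-MandyPhos (3.6 mol%), NaOTf (3 equiv), THF/DMSO, 60 °C, degassed
Reagents that add atoms: none
Why: Oxidative addition of zerovalent palladium into the C8–I bond gives an aryl complex of divalent palladium that, once the triflate salt has taken up iodide, binds the unsubstituted vinyl group of borate 6; the isopropenyl group then shifts from boron to the boron-bearing carbon anti to palladium, and reductive elimination joins the former vinyl CH2 to C8. This is the enantioselective conjunctive cross-coupling of bis(alkenyl)borates with aryl electrophiles, the established access to alpha-chiral allylic boronic esters. No ring closes; the two new bonds are C8–C1'' and C2''–C3''. The C2'' stereocentre is set by the chiral ferrocenyl bisphosphine on palladium, which selects the face of the bound vinyl group. The step needs the vinyl group to be activated and the isopropenyl group to migrate, which follows from palladium binding the less hindered alkene, and it needs the conjunctive path to outrun direct Suzuki–Miyaura transfer, which the wide-bite-angle ligand favours. The chromone carbonyl is protected from the Grignard reagent because 5 is used in deficit to 4 and is fully converted into the non-nucleophilic borate before 3 is added, and C8–I is the only carbon–halogen bond in 3.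

Step 4
Reactants: 7 (S)-allylic boronic ester
Product: 8 8-[(2S)-2-hydroxy-3-methylbut-3-en-1-yl]-3,5,7-tris(methoxymethoxy)-2-(4-methoxyphenyl)-4H-chromen-4-one
Conditions: 30% aq H2O2, 3 M aq NaOH, THF, 0 °C to rt; Na2S2O3 quench
Reagents that add atoms: hydrogen peroxide, OO
Why: Boronate oxidation, in which hydroperoxide adds to boron and C2'' migrates from boron to oxygen with retention and without allylic transposition, so the (S) centre of step 3 is carried over; the fully etherified flavone has no free 3-OH and a poorly electrophilic C2=C3 bond and should tolerate cold alkaline peroxide.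

Step 5
Reactants: 8 tris-MOM-protected (S)-allylic alcohol
Product: 9 3,5,7-trihydroxy-8-[(2S)-2-hydroxy-3-methylbut-3-en-1-yl]-2-(4-methoxyphenyl)-4H-chromen-4-one (2''-hydroxy-3''-en-anhydroicaritin)
Conditions: HCl (1.25 M in MeOH, diluted to ca. 0.5 M), MeOH/THF, rt to 35 °C
Reagents that add atoms: none
Why: Acid-catalysed acetal exchange with methanol cleaves the three MOM ethers as dimethoxymethane, the 5-O and 3-O acetals next to the carbonyl going first; dilute acid near room temperature is chosen so that neither ionisation of the secondary allylic alcohol nor protonation of the isopropenyl group with closure onto the 7-OH should compete, and C2'' is not touched.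

**Compound list**

1 | kaempferide, 3,5,7-trihydroxy-2-(4-methoxyphenyl)-4H-chromen-4-one | COc1ccc(cc1)-c1oc2cc(O)cc(O)c2c(=O)c1O | starting material
2 | 3,5,7-tris(methoxymethoxy)-2-(4-methoxyphenyl)-4H-chromen-4-one | COCOc1cc(OCOC)c2c(=O)c(OCOC)c(-c3ccc(OC)cc3)oc2c1 | intermediate
3 | 8-iodo-3,5,7-tris(methoxymethoxy)-2-(4-methoxyphenyl)-4H-chromen-4-one | COCOc1cc(OCOC)c2c(=O)c(OCOC)c(-c3ccc(OC)cc3)oc2c1I | intermediate
4 | isopropenylboronic acid pinacol ester | C=C(C)B1OC(C)(C)C(C)(C)O1 | starting material
5 | vinylmagnesium bromide | C=C[Mg]Br | starting material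
6 | bromomagnesium isopropenyl(vinyl)pinacolatoborate (ate complex, not isolated) | C=C(C)[B-]1(C=C)OC(C)(C)C(C)(C)O1.[Mg+2].[Br-] | intermediate
7 | 3,5,7-tris(methoxymethoxy)-2-(4-methoxyphenyl)-8-[(2S)-3-methyl-2-(4,4,5,5-tetramethyl-1,3,2-dioxaborolan-2-yl)but-3-en-1-yl]-4H-chromen-4-one | C=C(C)[C@@H](B1OC(C)(C)C(C)(C)O1)Cc1c(OCOC)cc(OCOC)c2c(=O)c(OCOC)c(-c3ccc(OC)cc3)oc12 | intermediate
8 | 8-[(2S)-2-hydroxy-3-methylbut-3-en-1-yl]-3,5,7-tris(methoxymethoxy)-2-(4-methoxyphenyl)-4H-chromen-4-one | C=C(C)[C@@H](O)Cc1c(OCOC)cc(OCOC)c2c(=O)c(OCOC)c(-c3ccc(OC)cc3)oc12 | intermediate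
9 | 3,5,7-trihydroxy-8-[(2S)-2-hydroxy-3-methylbut-3-en-1-yl]-2-(4-methoxyphenyl)-4H-chromen-4-one | C=C(C)[C@@H](O)Cc1c(O)cc(O)c2c(=O)c(O)c(-c3ccc(OC)cc3)oc12 | target

**Step count**

Total steps: 5. Longest linear sequence: 5 steps (1 to 2 to 3 to 7 to 8 to 9).

**Steps most likely to fail**

Step 3. The aryl group on palladium sits between the 7-O-MOM group and the ring oxygen, so alkene binding and the metallate shift may be slow. Iodide may stay on palladium and shut down the cationic pathway. Direct transfer of a vinyl or isopropenyl group, or beta-hydride elimination after the shift, may take over, and facial selectivity may erode with so hindered an aryl partner. The fallback sets out from 3 and comes back at 8.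
- Stille coupling of 3 with tributyl(3-methylbut-2-en-1-yl)stannane (Pd(PPh3)4, DMF, 90 °C) should give the 8-prenyl flavone 3,5,7-tris(methoxymethoxy)-2-(4-methoxyphenyl)-8-(3-methylbut-2-en-1-yl)-4H-chromen-4-one F1.
- Shi epoxidation of the trisubstituted prenyl alkene should give the (S)-epoxide 8-{[(2S)-3,3-dimethyloxiran-2-yl]methyl}-3,5,7-tris(methoxymethoxy)-2-(4-methoxyphenyl)-4H-chromen-4-one F2. The ketone catalyst is the L-sorbose-derived one, the antipode of the D-fructose-derived catalyst, with Oxone (2KHSO5·KHSO4·K2SO4) and K2CO3 in MeCN/dimethoxymethane/aqueous buffer at 0 °C. This ketone antipode is expected to deliver the (S) epoxide.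
- Epoxide-to-allylic-alcohol isomerisation with diethylaluminium 2,2,6,6-tetramethylpiperidide (toluene, 0 °C) should give 8. It removes a methyl proton and opens the tertiary C3''–O bond, so the C2''–O bond and its configuration are untouched.

Step 5. Acid may ionise the secondary allylic alcohol, or protonate the isopropenyl group so that the freed 7-OH closes a dihydropyran ring onto C3''. The 7-O-MOM group may also lag behind the other two, which would invite harsher acid. The fallback sets out from 8 and comes back at 9.
- TMSOTf and 2,2'-bipyridyl (CH2Cl2, 0 °C to rt) exchange the aryl MOM ethers for silyl ethers without Brønsted acid and silylate the C2'' hydroxyl. This should give the tetrakis(trimethylsilyl) ether 2-(4-methoxyphenyl)-3,5,7-tris(trimethylsilyloxy)-8-[(2S)-3-methyl-2-(trimethylsilyloxy)but-3-en-1-yl]-4H-chromen-4-one F3.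
- Brief treatment with aqueous methanol and catalytic K2CO3 under argon hydrolyses the four silyl ethers to give 9.

Step 2. Iodination of the carbonyl-deactivated ring A may stall without acid. Added acid would strip the labile 5-O-MOM group, after which substitution turns to C6, and forcing the reaction may also iodinate twice. The fallback sets out from 2 and comes back at 7.
- NBS (DMF, 0 °C to rt) is a stronger electrophile that needs no acid. It should give the 8-bromoflavone 8-bromo-3,5,7-tris(methoxymethoxy)-2-(4-methoxyphenyl)-4H-chromen-4-one F4.
- F4 is used in place of 3 in the conjunctive coupling of step 3 under the same catalyst and NaOTf. Aryl bromides are established partners there when a triflate salt scavenges the halide, and the product is 7.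

**Further compounds**

F1 | step 3 | 3,5,7-tris(methoxymethoxy)-2-(4-methoxyphenyl)-8-(3-methylbut-2-en-1-yl)-4H-chromen-4-one | CC(C)=CCc1c(OCOC)cc(OCOC)c2c(=O)c(OCOC)c(-c3ccc(OC)cc3)oc12
F2 | step 3 | 8-{[(2S)-3,3-dimethyloxiran-2-yl]methyl}-3,5,7-tris(methoxymethoxy)-2-(4-methoxyphenyl)-4H-chromen-4-one | CC1(C)[C@H](Cc2c(OCOC)cc(OCOC)c3c(=O)c(OCOC)c(-c4ccc(OC)cc4)oc23)O1
F3 | step 5 | 2-(4-methoxyphenyl)-3,5,7-tris(trimethylsilyloxy)-8-[(2S)-3-methyl-2-(trimethylsilyloxy)but-3-en-1-yl]-4H-chromen-4-one | C=C(C)[C@@H](O[Si](C)(C)C)Cc1c(O[Si](C)(C)C)cc(O[Si](C)(C)C)c2c(=O)c(O[Si](C)(C)C)c(-c3ccc(OC)cc3)oc12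
F4 | step 2 | 8-bromo-3,5,7-tris(methoxymethoxy)-2-(4-methoxyphenyl)-4H-chromen-4-one | COCOc1cc(OCOC)c2c(=O)c(OCOC)c(-c3ccc(OC)cc3)oc2c1Br
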